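**Retrosynthetic overview**

- Feature: the benzylic CH2 joins the lactam nitrogen to C1 of the arene, the one ring carbon that bears neither Br nor O. C1 sits between the C2 and C6 bromines and para to the C4 oxygen.
- Last disconnection: the two phenolic O–H groups are masked as methyl ethers, which are stable to strong acid and are cleaved at the end.
- Key disconnection: the N–CH2 and CH2–aryl bonds are cut together, giving pyrrolidin-2-one, formaldehyde and 1,2,5-tribromo-3,4-dimethoxybenzene, whose single C–H is the reacting carbon.
- The tribromoarene goes back to veratrole through 3,6-dibromoveratrole (double ortho-lithiation/bromination, then one electrophilic bromination).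
- Ring order: no ring is formed; the benzene ring and the γ-lactam ring are both bought.

Key step: step 3

Remark: the target has no stereogenic element, so it is a single achiral compound and no stereocontrol is needed. Paraformaldehyde is drawn as its monomer.

**Route**

Step 1
Reactants: 1 veratrole (1,2-dimethoxybenzene)
Product: 3 3,6-dibromoveratrole (1,4-dibromo-2,3-dimethoxybenzene), via 3,6-dilithioveratrole 2 (not isolated)
Conditions: n-BuLi (3 equiv), TMEDA (3 equiv), Et2O, 0 °C → reflux; then BrCCl2CCl2Br (3 equiv), THF, −78 °C → rt
Reagents that add atoms: 1,2-dibromo-1,1,2,2-tetrachloroethane, BrC(Cl)(Cl)C(Cl)(Cl)Br; n-butyllithium, [Li]CCCC (lithium, in intermediate 2 only)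
Why: Directed ortho-metalation, in which each methoxy group steers n-BuLi/TMEDA to its free ortho position to give the 3,6-dilithio species, followed by Br+ transfer from the dibromotetrachloroethane to both C–Li bonds.

Step 2
Reactants: 3 3,6-dibromoveratrole
Product: 4 1,2,5-tribromo-3,4-dimethoxybenzene (3,4,6-tribromoveratrole)
Conditions: Br2 (1.05 equiv), FeBr3 (5 mol %), CH2Cl2, 0 °C → rt, dark
Reagents that add atoms: bromine, BrBr
Why: Lewis-acid-catalysed electrophilic aromatic bromination; the two remaining C–H positions of 3 are equivalent by symmetry (each para to one methoxy group), so any monobromination gives 4, and the third bromine slows a fourth substitution.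

Step 3
Reactants: 4 1,2,5-tribromo-3,4-dimethoxybenzene; 5 pyrrolidin-2-one; 6 paraformaldehyde
Product: 9 1-(2,3,6-tribromo-4,5-dimethoxybenzyl)pyrrolidin-2-one, via 1-(hydroxymethyl)pyrrolidin-2-one 7 (not isolated), via N-methylidene-2-oxopyrrolidinium ion 8 (not isolated)
Conditions: 5 (1.5 equiv), (CH2O)n (1.3 equiv), K2CO3 (2 mol %), neat, 80 °C; then 4 (1.0 equiv), TfOH (10 equiv), CH2Cl2, 0 → 40 °C; aq. NaHCO3 work-up
Reagents that add atoms: none
Why: Lactam 5 and formaldehyde first give hemiaminal 7, which triflic acid ionises by loss of water to N-acyliminium ion 8; this attacks the one unsubstituted ring carbon of 4 (para to a methoxy group, between two bromines) and the arenium ion loses a proton, so the N–CH2 and CH2–aryl bonds are both made in one pot. The closest known reaction type is the Tscherniac–Einhorn amidomethylation, which in triflic acid extends to halogenated and other electron-poor arenes and is commonly run from the amide or lactam plus paraformaldehyde. No ring is closed and no stereocentre is formed. The step needs site selectivity, which the substrate fixes because only one aromatic C–H is left, and selectivity for mono-benzylation, which the three bromines secure by slowing both a second attack on 4 and re-ionisation of the benzylic C–N bond of 9 to a diarylmethane. The lactam is kept in excess over formaldehyde so that no free formaldehyde can hydroxymethylate the arene, and the non-basic lactam and the aryl methyl ethers should tolerate the acid at this temperature.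

Step 4
Reactants: 9 1-(2,3,6-tribromo-4,5-dimethoxybenzyl)pyrrolidin-2-one
Product: 11 1-[(2,3,6-tribromo-4,5-dihydroxyphenyl)methyl]pyrrolidin-2-one, via cyclic aryl bromoboronate 10 (not isolated)
Conditions: BBr3 (4 equiv), CH2Cl2, −78 °C → rt; then ice/H2O, 0 °C
Reagents that add atoms: boron tribromide, BrB(Br)Br (boron and bromine, in intermediate 10 only)
Why: Lewis-acid aryl methyl ether cleavage, in which BBr3 coordinates each methoxy oxygen and bromide removes the methyl group by SN2 to leave the cyclic borate 10 that water hydrolyses to the catechol; the lactam (which only binds one equivalent of BBr3), the benzylic C–N bond and the aryl bromides are not attacked, and the quench is aqueous rather than alcoholic so that the 4-hydroxybenzyl position is not solvolysed.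

**Compound list**

1 | veratrole (1,2-dimethoxybenzene) | COc1ccccc1OC | starting material
2 | 3,6-dilithioveratrole | COc1c([Li])ccc([Li])c1OC | intermediate
3 | 3,6-dibromoveratrole (1,4-dibromo-2,3-dimethoxybenzene) | COc1c(Br)ccc(Br)c1OC | intermediate
4 | 1,2,5-tribromo-3,4-dimethoxybenzene | COc1c(OC)c(Br)c(Br)cc1Br | intermediate
5 | pyrrolidin-2-one | O=C1CCCN1 | starting material
6 | paraformaldehyde (formaldehyde monomer drawn) | C=O | starting material
7 | 1-(hydroxymethyl)pyrrolidin-2-one | O=C1CCCN1CO | intermediate
8 | N-methylidene-2-oxopyrrolidinium ion (N-acyliminium cation, counter-ion triflate not drawn) | C=[N+]1CCCC1=O | intermediate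
9 | 1-(2,3,6-tribromo-4,5-dimethoxybenzyl)pyrrolidin-2-one | COc1c(OC)c(Br)c(Br)c(CN2CCCC2=O)c1Br | intermediate
10 | 1-[(2-bromo-4,5,7-tribromo-1,3,2-benzodioxaborol-6-yl)methyl]pyrrolidin-2-one (cyclic aryl bromoboronate; ring-Br at 4,5,7, B–Br at 2) | O=C1CCCN1Cc1c(Br)c2OB(Br)Oc2c(Br)c1Br | intermediate
11 | 1-[(2,3,6-tribromo-4,5-dihydroxyphenyl)methyl]pyrrolidin-2-one | O=C1CCCN1Cc1c(Br)c(O)c(O)c(Br)c1Br | target

**Summary**

Total step count: 4. Longest linear sequence: 4 steps, from veratrole 1.

**Steps most likely to fail**

Step 3. The N-acyliminium ion may add too slowly to the electron-poor ring, whose two methoxy groups are twisted out of conjugation by their ortho neighbours. Acid-promoted bromine transfer between arene molecules (ipso-protonation and loss of Br+) or ether cleavage could then overtake C–C bond formation. The fallback makes the aryl–carbon bond by carbanion chemistry and sets out from 4. The lone aromatic hydrogen, acidified by its two ortho bromines, is removed with LDA in THF at −78 °C to give (2,3,6-tribromo-4,5-dimethoxyphenyl)lithium F1. DMF, then an aqueous HCl quench, converts this into 2,3,6-tribromo-4,5-dimethoxybenzaldehyde F2. Reductive amination with methyl 4-aminobutanoate hydrochloride (Et3N, NaBH(OAc)3, ClCH2CH2Cl) gives methyl 4-[(2,3,6-tribromo-4,5-dimethoxybenzyl)amino]butanoate F3. Heating F3 in toluene with catalytic AcOH closes the lactam with loss of methanol, and the route is rejoined at 9.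

Step 1. The second metalation may be incomplete, and during the quench halogen–lithium exchange between aryl bromide already formed and remaining organolithium may scramble bromine, leaving mono-brominated and butylated material. The fallback sets out from 1. Dianion 2, generated as in step 1, is quenched with Me3SiCl to give 1,2-dimethoxy-3,6-bis(trimethylsilyl)benzene F4, whose C–Si bonds are inert to organolithiums and which can be purified, or re-subjected to metalation/silylation, before any bromine is introduced. Ipso-bromodesilylation with Br2 (2 equiv, CH2Cl2, 0 °C) then replaces each silyl group by bromine, and the route is rejoined at 3.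

Step 2. Stoichiometric control may be lost: 4 may brominate further while 3 is still present, or the Lewis acid may promote bromine migration or ether cleavage. The fallback sets out from 3 and fixes the bromine count through the amount of base. Deprotonation ortho to bromine with LDA (1.05 equiv, THF, −78 °C) gives (2,5-dibromo-3,4-dimethoxyphenyl)lithium F5, which is brominated with BrCCl2CCl2Br. Should F5 isomerise by halogen dance to (4,6-dibromo-2,3-dimethoxyphenyl)lithium F6, bromination of F6 leads to the same product, so the route is rejoined at 4 in either case.

**Further compounds**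

F1 | step 3 | (2,3,6-tribromo-4,5-dimethoxyphenyl)lithium | COc1c(OC)c(Br)c(Br)c([Li])c1Br
F2 | step 3 | 2,3,6-tribromo-4,5-dimethoxybenzaldehyde | COc1c(OC)c(Br)c(Br)c(C=O)c1Br
F3 | step 3 | methyl 4-[(2,3,6-tribromo-4,5-dimethoxybenzyl)amino]butanoate | COC(=O)CCCNCc1c(Br)c(Br)c(OC)c(OC)c1Br
F4 | step 1 | 1,2-dimethoxy-3,6-bis(trimethylsilyl)benzene | COc1c([Si](C)(C)C)ccc([Si](C)(C)C)c1OC
F5 | step 2 | (2,5-dibromo-3,4-dimethoxyphenyl)lithium | COc1c(OC)c(Br)c([Li])cc1Br
F6 | step 2 | (4,6-dibromo-2,3-dimethoxyphenyl)lithium | COc1c(OC)c([Li])c(Br)cc1Br
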